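**Plan**

- Retrosynthesis: the C3=C4 double bond of the dimethoxycoumarin is taken back to the 3,4-dihydrolactone. O1 is then excised from between C2 and C8a, which contracts the lactone to a 5,6-dimethoxyindan-1-one. Last, the bond between the umbelliferyl oxygen and the sp3 carbon next to the ketone is cut, giving an α-bromo ketone and umbelliferone.
- Enabling feature: in the dimethoxycoumarin, ring oxygen O1 lies between the carbonyl carbon C2 and the aryl carbon C8a, and C8a is para to the C6 methoxy. That is the pattern left when a para-methoxy-activated aryl carbon shifts from a ketone carbon to oxygen in a peracid oxidation.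
- Forward: indanone 1 is brominated to 2, umbelliferone 3 displaces bromide to give ether 4, and peracid (through adduct 5) enlarges the cyclopentanone to lactone 6. Dehydrogenation then gives target 7.
- Rings: the benzene ring of 1 and both rings of 3 are bought. The only ring made is the six-membered lactone, which arises by oxygen insertion into the five-membered ketone.
- Stereochemistry: 7 is achiral. The one stereocentre carried from 2 to 6 is racemic throughout and is erased in the last step.

Key step: step 3

Remark: because the target has no stereocentre, all chiral intermediates are used as racemates (5 as a mixture of racemic diastereomers), so their SMILES carry no stereodescriptors.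
Assumption: 5,6-dimethoxyindan-1-one, umbelliferone and (for one fallback) 2-hydroxy-4,5-dimethoxybenzaldehyde are purchased.

**Route**

Step 1
Reactants: 1 5,6-dimethoxyindan-1-one
Product: 2 2-bromo-5,6-dimethoxyindan-1-one (racemic)
Conditions: CuBr2 (2.1 equiv), EtOAc/CHCl3 (1:1), reflux
Reagents that add atoms: CuBr2, Br[Cu]Br
Why: α-bromination of an aryl ketone with CuBr2 goes through the enol at C2, the only enolisable carbon, and with no free Br2 present in quantity it should stop at the monobromide and spare the dimethoxyarene; the new C2 stereocentre forms racemic, which is all that is needed.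

Step 2
Reactants: 2 2-bromo-5,6-dimethoxyindan-1-one; 3 umbelliferone (7-hydroxy-2H-chromen-2-one)
Product: 4 5,6-dimethoxy-2-[(2-oxo-2H-chromen-7-yl)oxy]indan-1-one (racemic)
Conditions: 3 (1.1 equiv), K2CO3 (1.5 equiv), acetone, rt to 45 °C
Reagents that add atoms: none
Why: Williamson ether synthesis by SN2 displacement at an α-bromo ketone, where the acidic phenol 3 gives a soft, weakly basic phenoxide and the adjacent carbonyl accelerates substitution, so etherification should outrun dehydrobromination; the centre is inverted but stays racemic.

Step 3
Reactants: 4 5,6-dimethoxy-2-[(2-oxo-2H-chromen-7-yl)oxy]indan-1-one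
Product: 6 6,7-dimethoxy-3-[(2-oxo-2H-chromen-7-yl)oxy]chroman-2-one (racemic), via Criegee adduct 5 (not isolated)
Conditions: mCPBA (1.5 equiv), TsOH·H2O (0.2 equiv), CH2Cl2, 0 °C to rt, dark
Reagents that add atoms: mCPBA (3-chloroperoxybenzoic acid), OOC(=O)c1cccc(Cl)c1
Why: Baeyer–Villiger oxidation: the acid-activated ketone adds the peracid at C1 to give adduct 5, which forms the future O1–C2 bond, and the aryl carbon C7a then shifts from C1 to the proximal peroxide oxygen as 3-chlorobenzoate departs, which forms the C8a–O1 bond. The closest known reaction type is the peracid oxidation of 1-indanones to 3,4-dihydrocoumarins with aryl migration. The six-membered lactone is not closed by a cyclisation but arises by one-atom ring expansion of the five-membered ketone, both new ring bonds ending on the inserted oxygen. No stereocentre is created, and the racemic ether-bearing carbon is not the migrating atom, so it is carried over unchanged. The step needs aryl migration to beat migration of the secondary ether-bearing carbon C2: C7a is para to the C5 methoxy, which stabilises the positive charge building up in the bridged transition state, whereas the lone pairs of the C2 ether oxygen are drawn into the electron-poor coumarin, so that oxygen acts mainly as an inductive acceptor and makes C2 the poorer migrant. The C3=C4 bond of the umbelliferyl unit is electron-poor and should ignore the electrophilic peracid, and the small excess of oxidant at low temperature should protect the electron-rich ring of 6.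

Step 4
Reactants: 6 6,7-dimethoxy-3-[(2-oxo-2H-chromen-7-yl)oxy]chroman-2-one
Product: 7 daphnoretin methyl ether, 6,7-dimethoxy-3-[(2-oxo-2H-chromen-7-yl)oxy]-2H-chromen-2-one
Conditions: DDQ (1.5 equiv), 1,4-dioxane, reflux
Reagents that add atoms: none
Why: DDQ dehydrogenation of a dihydrocoumarin, in which hydride is taken from benzylic C4 (the cation is stabilised by the para C7 methoxy) and the acidic C3 proton is then lost to give the conjugated coumarin, erasing the stereocentre while the diaryl ether and both lactones stay untouched.

**Compound list**

1 | 5,6-dimethoxyindan-1-one | COc1cc2CCC(=O)c2cc1OC | starting material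
2 | 2-bromo-5,6-dimethoxyindan-1-one (racemic) | COc1cc2CC(Br)C(=O)c2cc1OC | intermediate
3 | umbelliferone (7-hydroxy-2H-chromen-2-one) | Oc1ccc2ccc(=O)oc2c1 | starting material
4 | 5,6-dimethoxy-2-[(2-oxo-2H-chromen-7-yl)oxy]indan-1-one (racemic) | COc1cc2CC(Oc3ccc4ccc(=O)oc4c3)C(=O)c2cc1OC | intermediate
5 | Criegee adduct, 1-hydroxy-5,6-dimethoxy-2-[(2-oxo-2H-chromen-7-yl)oxy]indan-1-yl 3-chloroperoxybenzoate (racemic diastereomers) | COc1cc2CC(Oc3ccc4ccc(=O)oc4c3)C(O)(OOC(=O)c5cccc(Cl)c5)c2cc1OC | intermediate (not isolated)
6 | 6,7-dimethoxy-3-[(2-oxo-2H-chromen-7-yl)oxy]chroman-2-one (racemic) | COc1cc2CC(Oc3ccc4ccc(=O)oc4c3)C(=O)Oc2cc1OC | intermediate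
7 | daphnoretin methyl ether, 6,7-dimethoxy-3-[(2-oxo-2H-chromen-7-yl)oxy]-2H-chromen-2-one | COc1cc2cc(Oc3ccc4ccc(=O)oc4c3)c(=O)oc2cc1OC | target

**Count**

Total steps: 4. Longest linear sequence: 4 steps (1 to 7); umbelliferone 3 enters at step 2.

**Steps most likely to fail**

1. Step 3. The ether-bearing carbon may migrate in place of the aryl carbon, so that oxygen is inserted on the wrong side of the carbonyl, or the peracid may go on to oxidise the electron-rich ring. The fallback gives up the ring expansion and builds the 3-aryloxycoumarin by condensation; it sets out from 3 and returns to the route at 7. Umbelliferone 3 is O-alkylated with tert-butyl bromoacetate (K2CO3, acetone) to tert-butyl [(2-oxo-2H-chromen-7-yl)oxy]acetate F1. The ester is cleaved with TFA in CH2Cl2 to [(2-oxo-2H-chromen-7-yl)oxy]acetic acid F2. F2 is then condensed with 2-hydroxy-4,5-dimethoxybenzaldehyde (O=Cc1cc(OC)c(OC)cc1O) under Perkin conditions (Ac2O, Et3N, 120 °C), which should give 7 directly by acylation, intramolecular aldol condensation and dehydration.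

2. Step 2. Base may dehydrobrominate 2 to an indenone that polymerises, or 2 may self-condense, faster than the phenoxide substitutes. The fallback replaces the SN2 reaction by a carbenoid O–H insertion; it sets out from 1 and returns at 4. Indanone 1 is formylated (HCO2Et, NaH, THF) to (2Z)-2-(hydroxymethylene)-5,6-dimethoxyindan-1-one F3. Deformylative diazo transfer (TsN3, Et3N, CH2Cl2) converts F3 into 2-diazo-5,6-dimethoxyindan-1-one F4. Slow addition of F4 to 3 and catalytic Rh2(OAc)4 in 1,2-dichloroethane at 60 °C should give ether 4 by O–H insertion.

3. Step 4. Dehydrogenation may stall, or DDQ may degrade the electron-rich ring at the temperature needed. The fallback introduces the double bond by selenoxide elimination; it sets out from 6 and returns at 7. Lactone 6 is deprotonated at C3 (LiN(SiMe3)2, THF, −78 °C) and trapped with PhSeBr to give 6,7-dimethoxy-3-[(2-oxo-2H-chromen-7-yl)oxy]-3-(phenylselanyl)chroman-2-one F5. Oxidation with H2O2 (CH2Cl2, 0 °C) gives the selenoxide 3-(benzeneseleninyl)-6,7-dimethoxy-3-[(2-oxo-2H-chromen-7-yl)oxy]chroman-2-one F6. On warming to rt, F6 should undergo syn-elimination towards C4, the only position with a β-hydrogen, to give 7.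

Further compounds
F1 | step 3 | tert-butyl [(2-oxo-2H-chromen-7-yl)oxy]acetate | CC(C)(C)OC(=O)COc1ccc2ccc(=O)oc2c1
F2 | step 3 | [(2-oxo-2H-chromen-7-yl)oxy]acetic acid | OC(=O)COc1ccc2ccc(=O)oc2c1
F3 | step 2 | (2Z)-2-(hydroxymethylene)-5,6-dimethoxyindan-1-one (enol tautomer of the 2-formyl ketone) | COc1cc2C/C(=C/O)C(=O)c2cc1OC
F4 | step 2 | 2-diazo-5,6-dimethoxyindan-1-one | COc1cc2CC(=[N+]=[N-])C(=O)c2cc1OC
F5 | step 4 | 6,7-dimethoxy-3-[(2-oxo-2H-chromen-7-yl)oxy]-3-(phenylselanyl)chroman-2-one (racemic) | COc1cc2CC(Oc3ccc4ccc(=O)oc4c3)([Se]c3ccccc3)C(=O)Oc2cc1OC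
F6 | step 4 | 3-(benzeneseleninyl)-6,7-dimethoxy-3-[(2-oxo-2H-chromen-7-yl)oxy]chroman-2-one (racemic diastereomers) | COc1cc2CC(Oc3ccc4ccc(=O)oc4c3)([Se](=O)c3ccccc3)C(=O)Oc2cc1OC
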